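If you put the product at 25 min against [added ligand] on logarithmic axes, your hunch that the new flask is just the next point down the line becomes a number.

the same everywhere: substrate 0.80 M (in portions, 3); free catalyst 26 mM
- south-west: partner 0.76 M; added ligand 36 mM; run made earlier; portions every 8.0 min
- south: partner 0.76 M; added ligand 55 mM; run made earlier; portions every 8.0 min
- north-east: partner 1.1 M; added ligand 73 mM; run made earlier; portions every 8.0 min
- flask: partner 0.760 M; added ligand 73 mM; the portions of substrate follow each other after 8.0 min, the first at the start; time 25 min

| run | time / min | product / % | substrate / % |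
|---|---|---|---|
| south-west | 6.00 | 4.4 | 29.5 |
| south-west | 12.0 | 8.5 | 57.2 |
| south-west | 20.0 | 18.7 | 81.7 |
| south-west | 25.0 | 25.6 | 73.3 |
| south | 3.00 | 0.8 | 32.6 |
| south | 8.00 | 1.9 | 29.4 |
| south | 15.0 | 9.0 | 57.2 |
| south | 25.0 | 18.7 | 81.0 |
| north-east | 2.00 | 0 | 32.6 |
| north-east | 5.00 | 2.1 | 31.7 |
| north-east | 10.0 | 4.3 | 62.8 |
| north-east | 25.0 | 16.6 | 83.4 |

(each reading ± 0.5 percentage points)



- amount of product in percent of the substrate charged, at 80 s, 6.0 min and 25 min

The south-west and south runs have the flask's partner charge, and they read 25.6% at 36 mM and 18.7% at 55 mM. In powers of ten, the product falls by 0.136 while [added ligand] rises by 0.184. The quantity I keep is the ratio of these two, the fall in log product per unit rise in log [added ligand], an apparent order in added ligand. It reads 0.741, with the scatter of two readings in it.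

Carrying that slope from 55 mM to 73 mM, I get 15.2% for the flask at 25 min. The north-east run has the flask's ligand but more partner, and it reads 16.6%, above my number. My slope speaks of 25 min and nothing earlier.

The forecast gives 0.3%, 1.7% and 13.5%, on the ground that “more added ligand slows product formation”. Its last value is lower than mine.

The flask gives 0.375% at 80 s, 2.01% at 6.0 min and 15.6% at 25 min, so the forecast held, and my number lies 0.40 percentage points below the last.

    substrate + free catalyst → catalyst intermediate A (k = 2.02 L mol⁻¹ min⁻¹)
    free catalyst + added ligand ⇌ idle complex, settled at all times (K = 68.2 L mol⁻¹)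
    catalyst intermediate B → free catalyst + product (k = 255 min⁻¹)
    partner + catalyst intermediate A → catalyst intermediate B (k = 4.25 L mol⁻¹ min⁻¹)

At 25.0 min the flask holds 71.1% of its catalyst as idle complex and 19.1% as free catalyst. The same logarithmic reckoning on the simulated flask with twice the partner, which gives 16.5%, yields a partner slope of 0.0815, smaller than the ligand slope of 0.741 read from the two runs by a factor of 9.10.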